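**Retrosynthetic overview**

1. Target 23 ⇐ hydroxy ester 21 (O‑sulfation, ester hydrolysis) ⇐ silyl ether 20 (desilylation).
2. 20 ⇐ linear hexaenoate 19 by one intramolecular Diels–Alder reaction. Ring B (bond C4a–C8a) and ring A (bond C1–C2) close in the same step, and the tether‑cis diene forces the cis ring fusion.
3. 19 ⇐ aldehyde 14 + C6 phosphonate 17 (Horner–Wadsworth–Emmons).
4. 14 ⇐ epoxy alcohol 12 (1,2‑hydride shift) ⇐ (Z)‑allylic alcohol 11 by Sharpless epoxidation. This C–O bond formation sets the first stereocentre (C7–O of the target) and all others are relayed from it.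
5. 11 ⇐ trienal 7 ⇐ dienal 3 ⇐ tiglic aldehyde 1.

Assumption: the target is taken as the free hydrogen sulfate / carboxylic acid as drawn, released from its dilithium salt by cold acidification.

**Step 1**
Reactants: 1 (E)-2-methylbut-2-enal; 2 2-(triphenylphosphoranylidene)propanal
Product: 3 (2E,4E)-2,4-dimethylhexa-2,4-dienal
Conditions: 1 (2 equiv), toluene, 110 °C, 24 h
Reagents that add atoms: none
Why: Wittig olefination with a stabilised formyl ylide gives the (E)-trisubstituted enal, and excess 1 suppresses a second homologation.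

**Step 2**
Reactants: 3 (2E,4E)-2,4-dimethylhexa-2,4-dienal; 4 (4-ethoxy-4-oxobutyl)triphenylphosphonium bromide
Product: 6 ethyl (4Z,6E,8E)-6,8-dimethyldeca-4,6,8-trienoate, via ethyl 4-(triphenylphosphoranylidene)butanoate 5 (not isolated)
Conditions: 4, NaN(SiMe3)2, THF, −78 °C; then 3, −78 °C → rt
Reagents that add atoms: none
Why: Lithium-free Wittig reaction of a non-stabilised ylide with the enal is kinetically Z-selective and installs the tether-cis alkene of the future diene.

**Step 3**
Reactants: 6 ethyl (4Z,6E,8E)-6,8-dimethyldeca-4,6,8-trienoate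
Product: 7 (4Z,6E,8E)-6,8-dimethyldeca-4,6,8-trienal
Conditions: i-Bu2AlH (1.05 equiv), CH2Cl2, −78 °C; MeOH, aq. potassium sodium tartrate
Reagents that add atoms: none
Why: Partial hydride reduction of the ester stops at the aldehyde because the tetrahedral aluminium hemiacetal is stable at −78 °C, and the triene is inert.

**Step 4**
Reactants: 7 (4Z,6E,8E)-6,8-dimethyldeca-4,6,8-trienal; 8 ethyltriphenylphosphonium bromide
Product: 11 (2Z,6Z,8E,10E)-2,8,10-trimethyldodeca-2,6,8,10-tetraen-1-ol, via ethylidenetriphenylphosphorane 9 (not isolated), via lithium beta-oxido ylide 10 (not isolated)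
Conditions: 8, n-BuLi, THF, 0 °C; 7, −78 °C; n-BuLi, −78 → −30 °C; (CH2O)n, 0 °C → rt
Reagents that add atoms: paraformaldehyde (formaldehyde), C=O
Why: Corey–Schlosser β-oxido ylide olefination, in which the betaine is deprotonated and trapped with formaldehyde, loses the original aldehyde oxygen as Ph3PO and places CH2OH cis to the chain, giving the (Z)-2-methyl allylic alcohol.

**Step 5**
Reactants: 11 (2Z,6Z,8E,10E)-2,8,10-trimethyldodeca-2,6,8,10-tetraen-1-ol
Product: 12 [(2R,3S)-3-[(3Z,5E,7E)-5,7-dimethylnona-3,5,7-trien-1-yl]-2-methyloxiran-2-yl]methanol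
Conditions: Ti(OiPr)4 (10 mol %), D-(−)-diisopropyl tartrate (12 mol %), t-BuOOH, 4 Å MS, CH2Cl2, −20 °C
Reagents that add atoms: tert-butyl hydroperoxide, CC(C)(C)OO
Why: Sharpless asymmetric epoxidation is directed by the allylic hydroxyl, so the triene is untouched, and D-(−)-tartrate delivers oxygen to the face that gives the (2R,3S)-epoxide, creating the C–O stereocentre that becomes C7–O of the target.

**Step 6**
Reactants: 12 [(2R,3S)-3-[(3Z,5E,7E)-5,7-dimethylnona-3,5,7-trien-1-yl]-2-methyloxiran-2-yl]methanol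
Product: 14 (2S,3S,6Z,8E,10E)-3-[(tert-butyldimethylsilyl)oxy]-2,8,10-trimethyldodeca-6,8,10-trienal, via epoxy silyl ether 13 (not isolated)
Conditions: TBSOTf (1.5 equiv), i-Pr2NEt, 4 Å MS, CH2Cl2, −42 °C
Reagents that add atoms: tert-butyldimethylsilyl trifluoromethanesulfonate, CC(C)(C)[Si](C)(C)OS(=O)(=O)C(F)(F)F
Why: Silyl-triflate-triggered semipinacol-type rearrangement of the epoxy silyl ether (non-aldol aldol) opens the tertiary C2–O bond with an anti 1,2-hydride shift from CH2OSi, inverting C2 while the C3–O bond is retained, so the methyl group (future C8) ends up anti to the silylated oxygen.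

**Step 7**
Reactants: 15 ethyl (2E,4E)-hexa-2,4-dienoate (ethyl sorbate)
Product: 16 ethyl (2E,4E)-6-bromohexa-2,4-dienoate
Conditions: NBS, (PhCO2)2 (cat.), PhCF3, reflux
Reagents that add atoms: N-bromosuccinimide, O=C1CCC(=O)N1Br
Why: Wohl–Ziegler radical bromination occurs at the terminal methyl because the delocalised radical is brominated where conjugation with the ester is kept.

**Step 8**
Reactants: 16 ethyl (2E,4E)-6-bromohexa-2,4-dienoate
Product: 17 ethyl (2E,4E)-6-(diethoxyphosphoryl)hexa-2,4-dienoate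
Conditions: P(OEt)3, neat, 120 °C
Reagents that add atoms: triethyl phosphite, CCOP(OCC)OCC
Why: Michaelis–Arbuzov reaction of the primary allylic bromide gives the phosphonate with loss of bromoethane.

**Step 9**
Reactants: 14 (2S,3S,6Z,8E,10E)-3-[(tert-butyldimethylsilyl)oxy]-2,8,10-trimethyldodeca-6,8,10-trienal; 17 ethyl (2E,4E)-6-(diethoxyphosphoryl)hexa-2,4-dienoate
Product: 19 ethyl (2E,4E,6E,8R,9S,12Z,14E,16E)-9-[(tert-butyldimethylsilyl)oxy]-8,14,16-trimethyloctadeca-2,4,6,12,14,16-hexaenoate, via lithiated phosphonate 18 (not isolated)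
Conditions: 17, LiN(SiMe3)2, THF, −78 °C; then 14, −78 → 0 °C
Reagents that add atoms: none
Why: Vinylogous Horner–Wadsworth–Emmons olefination with a stabilised phosphonate anion is E-selective, and the low temperature keeps the α-methyl aldehyde from epimerising.

**Step 10**
Reactants: 19 ethyl (2E,4E,6E,8R,9S,12Z,14E,16E)-9-[(tert-butyldimethylsilyl)oxy]-8,14,16-trimethyloctadeca-2,4,6,12,14,16-hexaenoate
Product: 20 ethyl (2E,4E)-5-[(1S,2R,4aS,7S,8R,8aR)-2-[(2E)-but-2-en-2-yl]-7-[(tert-butyldimethylsilyl)oxy]-3,8-dimethyl-1,2,4a,5,6,7,8,8a-octahydronaphthalen-1-yl]penta-2,4-dienoate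
Conditions: Me2AlCl (1.5 equiv), CH2Cl2 (0.005 M), −78 → −20 °C; aq. potassium sodium tartrate
Reagents that add atoms: none
Why: Proposed new method: a Lewis-acid-promoted intramolecular Diels–Alder reaction in which Me2AlCl on the ester carbonyl lowers the LUMO of the whole trienoate and the tether-cis (12Z) diene adds to the remote C6=C7 alkene, the only dienophile the four-carbon tether can reach; the cis tether allows only the cis-fused transition state with the dienoate arm endo (fixing C1, C2, C4a and C8a relative to each other), the face is chosen by the chair-like tether that keeps the OTBS group equatorial and avoids its syn-axial clash with C1 (C8 methyl axial), and the low temperature is meant to outrun the thermal 1,5-hydrogen shift of the cis diene; the closest known reaction types are the alkylaluminium chloride-promoted intramolecular Diels–Alder reaction of deca-2,7,9-trienoates and the thermal intramolecular Diels–Alder reaction of (Z)-dienes.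

**Step 11**
Reactants: 20 (silyl ether, as above)
Product: 21 ethyl (2E,4E)-5-[(1S,2R,4aS,7S,8R,8aR)-2-[(2E)-but-2-en-2-yl]-7-hydroxy-3,8-dimethyl-1,2,4a,5,6,7,8,8a-octahydronaphthalen-1-yl]penta-2,4-dienoate
Conditions: HF·pyridine, pyridine, THF, 0 °C → rt
Reagents that add atoms: none
Why: Fluoride-driven desilylation (strong Si–F bond) under pyridine buffering frees the C7 hydroxyl without touching the alkenes or the ester.

**Step 12**
Reactants: 21 (hydroxy ester, as above)
Product: 23 (2E,4E)-5-[(1S,2R,4aS,7S,8R,8aR)-2-[(2E)-but-2-en-2-yl]-3,8-dimethyl-7-(sulfooxy)-1,2,4a,5,6,7,8,8a-octahydronaphthalen-1-yl]penta-2,4-dienoic acid, via pyridinium sulfate ethyl ester 22 (not isolated)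
Conditions: SO3·pyridine (5 equiv), pyridine, 40 °C; then LiOH, THF/MeOH/H2O, rt; cold aq. HCl to pH 2, C18 desalting
Reagents that add atoms: sulfur trioxide–pyridine complex, O=S(=O)([O-])[n+]1ccccc1; lithium hydroxide, [Li+].[OH-]
Why: O-sulfation with SO3·pyridine forms the S–O bond at oxygen, so the C7–O bond and its configuration are retained, and the sulfate monoester survives the hydroxide saponification of the ethyl ester.

**Compound list**

1 | (E)-2-methylbut-2-enal (tiglic aldehyde) | C/C=C(\C)C=O | starting material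
2 | 2-(triphenylphosphoranylidene)propanal | CC(C=O)=P(c1ccccc1)(c1ccccc1)c1ccccc1 | starting material
3 | (2E,4E)-2,4-dimethylhexa-2,4-dienal | C/C=C(C)/C=C(C)/C=O | intermediate
4 | (4-ethoxy-4-oxobutyl)triphenylphosphonium bromide | CCOC(=O)CCC[P+](c1ccccc1)(c1ccccc1)c1ccccc1.[Br-] | starting material
5 | ethyl 4-(triphenylphosphoranylidene)butanoate | CCOC(=O)CCC=P(c1ccccc1)(c1ccccc1)c1ccccc1 | intermediate
6 | ethyl (4Z,6E,8E)-6,8-dimethyldeca-4,6,8-trienoate | C/C=C(C)/C=C(C)/C=C\CCC(=O)OCC | intermediate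
7 | (4Z,6E,8E)-6,8-dimethyldeca-4,6,8-trienal | C/C=C(C)/C=C(C)/C=C\CCC=O | intermediate
8 | ethyltriphenylphosphonium bromide | CC[P+](c1ccccc1)(c1ccccc1)c1ccccc1.[Br-] | starting material
9 | ethylidenetriphenylphosphorane | CC=P(c1ccccc1)(c1ccccc1)c1ccccc1 | intermediate
10 | lithium (6Z,8E,10E)-8,10-dimethyl-2-(triphenylphosphoranylidene)dodeca-6,8,10-trien-3-olate | C/C=C(C)/C=C(C)/C=C\CCC([O-])C(C)=P(c1ccccc1)(c1ccccc1)c1ccccc1.[Li+] | intermediate
11 | (2Z,6Z,8E,10E)-2,8,10-trimethyldodeca-2,6,8,10-tetraen-1-ol | C/C=C(C)/C=C(C)/C=C\CC/C=C(/C)CO | intermediate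
12 | [(2R,3S)-3-[(3Z,5E,7E)-5,7-dimethylnona-3,5,7-trien-1-yl]-2-methyloxiran-2-yl]methanol | C/C=C(C)/C=C(C)/C=C\CC[C@@H]1O[C@]1(C)CO | intermediate
13 | tert-butyl{[(2R,3S)-3-[(3Z,5E,7E)-5,7-dimethylnona-3,5,7-trien-1-yl]-2-methyloxiran-2-yl]methoxy}dimethylsilane | C/C=C(C)/C=C(C)/C=C\CC[C@@H]1O[C@]1(C)CO[Si](C)(C)C(C)(C)C | intermediate
14 | (2S,3S,6Z,8E,10E)-3-[(tert-butyldimethylsilyl)oxy]-2,8,10-trimethyldodeca-6,8,10-trienal | C/C=C(C)/C=C(C)/C=C\CC[C@H](O[Si](C)(C)C(C)(C)C)[C@H](C)C=O | intermediate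
15 | ethyl (2E,4E)-hexa-2,4-dienoate (ethyl sorbate) | C/C=C/C=C/C(=O)OCC | starting material
16 | ethyl (2E,4E)-6-bromohexa-2,4-dienoate | BrC/C=C/C=C/C(=O)OCC | intermediate
17 | ethyl (2E,4E)-6-(diethoxyphosphoryl)hexa-2,4-dienoate | CCOC(=O)/C=C/C=C/CP(=O)(OCC)OCC | intermediate
18 | lithium salt of the C6 carbanion of 17 | CCOC(=O)/C=C/C=C/[CH-]P(=O)(OCC)OCC.[Li+] | intermediate
19 | ethyl (2E,4E,6E,8R,9S,12Z,14E,16E)-9-[(tert-butyldimethylsilyl)oxy]-8,14,16-trimethyloctadeca-2,4,6,12,14,16-hexaenoate | C/C=C(C)/C=C(C)/C=C\CC[C@H](O[Si](C)(C)C(C)(C)C)[C@H](C)/C=C/C=C/C=C/C(=O)OCC | intermediate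
20 | ethyl (2E,4E)-5-[(1S,2R,4aS,7S,8R,8aR)-2-[(2E)-but-2-en-2-yl]-7-[(tert-butyldimethylsilyl)oxy]-3,8-dimethyl-1,2,4a,5,6,7,8,8a-octahydronaphthalen-1-yl]penta-2,4-dienoate | C/C=C(\C)[C@@H]1C(C)=C[C@H]2CC[C@H](O[Si](C)(C)C(C)(C)C)[C@H](C)[C@H]2[C@@H]1/C=C/C=C/C(=O)OCC | intermediate
21 | ethyl (2E,4E)-5-[(1S,2R,4aS,7S,8R,8aR)-2-[(2E)-but-2-en-2-yl]-7-hydroxy-3,8-dimethyl-1,2,4a,5,6,7,8,8a-octahydronaphthalen-1-yl]penta-2,4-dienoate | C/C=C(\C)[C@@H]1C(C)=C[C@H]2CC[C@H](O)[C@H](C)[C@H]2[C@@H]1/C=C/C=C/C(=O)OCC | intermediate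
22 | pyridinium salt of ethyl (2E,4E)-5-[(1S,2R,4aS,7S,8R,8aR)-2-[(2E)-but-2-en-2-yl]-3,8-dimethyl-7-(sulfonatooxy)-1,2,4a,5,6,7,8,8a-octahydronaphthalen-1-yl]penta-2,4-dienoate | C/C=C(\C)[C@@H]1C(C)=C[C@H]2CC[C@H](OS(=O)(=O)[O-])[C@H](C)[C@H]2[C@@H]1/C=C/C=C/C(=O)OCC.c1cc[nH+]cc1 | intermediate
23 | (2E,4E)-5-[(1S,2R,4aS,7S,8R,8aR)-2-[(2E)-but-2-en-2-yl]-3,8-dimethyl-7-(sulfooxy)-1,2,4a,5,6,7,8,8a-octahydronaphthalen-1-yl]penta-2,4-dienoic acid | C/C=C(\C)[C@@H]1C(C)=C[C@H]2CC[C@H](OS(=O)(=O)O)[C@H](C)[C@H]2[C@@H]1/C=C/C=C/C(=O)O | target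

**Step count**

Total: 12 steps. Longest linear sequence: 10 steps (1, 2, 3, 4, 5, 6, 9, 10, 11, 12); steps 7 and 8 make the phosphonate in a side branch.

**Three steps most likely to fail**

Step 10 (the proposed new cycloaddition). The Lewis acid may fail to activate the remote alkene, or may isomerise or oligomerise the electron-rich triene. The fallback sets out from 19 and comes back at 20 and uses known chemistry: 19 is heated at 0.005 M in degassed toluene with a trace of 2,6-di-tert-butyl-4-methylphenol at 110–130 °C in a sealed vessel. The thermal intramolecular Diels–Alder reaction of tether-cis dienes is established and can only give the cis-fused ring system; the expected loss is to the competing 1,5-hydrogen shift and a lower facial ratio. No further compound arises on this way (F0).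

Step 6 (hydride-shift rearrangement). The nearby nucleophilic triene may capture the opening tertiary epoxide carbon instead of the hydride. The fallback sets out from 7 and comes back at 14, replacing steps 4 to 6 by a C–C bond-forming approach. L-Proline-catalysed anti-selective cross-aldol reaction of 7 with propanal (slow addition, DMF, 4 °C) gives (2S,3S,6Z,8E,10E)-3-hydroxy-2,8,10-trimethyldodeca-6,8,10-trienal F1, which is silylated at once with TBSOTf and 2,6-lutidine in CH2Cl2 at −78 °C to give 14. The weakness is cross- versus self-aldol selectivity with an unbranched acceptor.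

Step 4 (β-oxido ylide olefination). The yield and the Z:E ratio can be moderate with an enolisable aldehyde. The fallback sets out from 7 and comes back at 11. Still–Gennari olefination of 7 with methyl 2-[bis(2,2,2-trifluoroethoxy)phosphoryl]propanoate, KN(SiMe3)2 and 18-crown-6 in THF at −78 °C gives methyl (2Z,6Z,8E,10E)-2,8,10-trimethyldodeca-2,6,8,10-tetraenoate F2. Reduction of F2 with i-Bu2AlH (2.2 equiv) in CH2Cl2 at −78 °C returns 11, at the cost of one extra step.

**Further compounds**

F0 | step 10 | none | none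
F1 | step 6 | (2S,3S,6Z,8E,10E)-3-hydroxy-2,8,10-trimethyldodeca-6,8,10-trienal | C/C=C(C)/C=C(C)/C=C\CC[C@H](O)[C@H](C)C=O
F2 | step 4 | methyl (2Z,6Z,8E,10E)-2,8,10-trimethyldodeca-2,6,8,10-tetraenoate | C/C=C(C)/C=C(C)/C=C\CC/C=C(/C)C(=O)OC
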